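- Saturday's run reads ring 34.4% against open dimer 8.9% at 50.0 min, which is 79.4% as ring over ring plus open dimer, the clean share (a selectivity between these two).

| flask | starting material | activator | temperature | remark | time |
|---|---|---|---|---|---|
| Friday's | 0.25 M | 0.18 M | 25 °C | run made earlier |  |
| Saturday's | 0.25 M | 0.41 M | 40 °C | run made earlier |  |
| Tuesday's | 0.50 M | 0.275 M | 25 °C | run made earlier |  |
| zeta | 0.25 M | 0.275 M | 50 °C |  | 50 min |
| gamma | 0.25 M | 0.275 M | 30 °C |  | 50 min |

| run | time / min | ring / % | open dimer / % |
|---|---|---|---|
| Friday's | 8.00 | 0.4 | 0 |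
| Friday's | 30.0 | 2.9 | 3.9 |
| Friday's | 50.0 | 5.1 | 6.6 |
| Friday's | 60.0 | 6.0 | 6.4 |
| Friday's | 90.0 | 7.5 | 7.2 |
| Friday's | 150 | 11.4 | 9.7 |
| Friday's | 180 | 14.0 | 11.1 |
| Saturday's | 12.0 | 11.0 | 7.3 |
| Saturday's | 25.0 | 25.2 | 7.8 |
| Saturday's | 30.0 | 26.6 | 8.6 |
| Saturday's | 50.0 | 34.4 | 8.9 |
| Saturday's | 60.0 | 38.2 | 9.4 |
| Saturday's | 80.0 | 37.9 | 9.4 |
| Tuesday's | 15.0 | 0 | 3.7 |
| Tuesday's | 30.0 | 2.5 | 5.8 |
| Tuesday's | 50.0 | 5.1 | 7.4 |
| Tuesday's | 80.0 | 5.8 | 8.8 |
| Tuesday's | 180 | 11.3 | 10.1 |

(scatter of a reading: 1 percentage point)

1. the best flask by share of ring in all that became ring or open dimer or side product; "all alike" if 1.5 percentage points covers them all (zeta / gamma / all alike)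
2. share of ring in all that became ring or open dimer or side product, zeta
3. share of ring in all that became ring or open dimer or side product, gamma

- percentages count the starting material that a species holds: one open dimer or side product or self-condensation product counts as two
- on the list of suspects stand: 2 starting material -> self-condensation product; starting material + ring -> side product; activated form -> ring; starting material + activator -> activated form; starting material + activated form -> open dimer

- Side product adds to the bottom of the asked share and not to the clean one, so the asked share stands at or below the clean share; no reading shows side product.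
- From above, for zeta: Saturday's ring plus open dimer reads 47.3% at 80.0 min, and zeta has less activator though it runs hotter; as a judgement, I allow it no higher total. Open dimer at 50.0 min read lowest on Friday, 6.6%, which puts my estimated ceiling of the clean share at 86.0%.
- From below: zeta is hotter than Saturday's run, and the clean share read 43.6% on Friday, a run colder and with less activator than Saturday's. I take 79.4% as my estimated floor for zeta.
- The forecast names zeta, with 83% for zeta and 52% for gamma, and allows “some side product possible (few %)”. Its zeta figure is an asked share, yet it stands inside my bracket for the clean share.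
- The flask gives zeta as best, with 73.3% for zeta and 49.8% for gamma. Zeta's clean share is 83.1%, above 79.4%, and with side product at 5.16% the asked share falls below that floor.

    2 starting material → self-condensation product (k = 0.0160 M⁻¹ s⁻¹, Ea = 78.0 kJ mol⁻¹)
    starting material + ring → side product (k = 0.00670 M⁻¹ s⁻¹, Ea = 48.0 kJ mol⁻¹)
    activated form → ring (k = 0.00280 s⁻¹, Ea = 81.0 kJ mol⁻¹)
    starting material + activator → activated form (k = 0.00890 M⁻¹ s⁻¹, Ea = 78.0 kJ mol⁻¹)
    starting material + activated form → open dimer (k = 0.00690 M⁻¹ s⁻¹, Ea = 55.0 kJ mol⁻¹)
    (constants at 50 °C)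

- At the start of gamma, starting material goes to activated form at 0.31 of the rate at which it goes to self-condensation product. Zeta at 50.0 min holds 56.5% as self-condensation product against 31.8% as ring.
- Gamma left until 2.0 h has a clean share of 68.3%, below Saturday's 79.4%. With side product at 6.67%, its computed share is 56.7%.

The runs were computed from invented constants; noise was put on by code.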